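Read the end of each earlier run first, the chair told the meeting, then say what more coupling partner buys.

| setting | maple | elm | green | teal | violet |
|---|---|---|---|---|---|
| substrate | 20 mM | 20 mM | 20 mM | 20 mM | 20 mM |
| coupling partner | 33 mM | 120 mM | 24.0 mM | 48.0 mM | 96.0 mM |
| free catalyst | 40 µM | 40 µM | 40 µM | 40 µM | 40 µM |
| remark | run made earlier | run made earlier |  |  |  |
| time |  |  | 3.0 h | 3.0 h | 3.0 h |

| run | time / h | substrate / % | product / % |
|---|---|---|---|
| maple | 0.667 | 90.2 | 10.8 |
| maple | 1.33 | 81.0 | 19.9 |
| maple | 2.00 | 72.4 | 27.3 |
| maple | 2.50 | 64.5 | 33.9 |
| maple | 3.00 | 59.8 | 40.0 |
| elm | 0.667 | 87.8 | 14.0 |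
| elm | 1.33 | 74.3 | 24.3 |
| elm | 2.00 | 63.5 | 36.3 |
| elm | 2.50 | 55.7 | 44.5 |
| elm | 3.00 | 49.0 | 52.0 |

(scatter of a reading: 1 percentage point)

- part of the substrate that has reacted at the end, green
- part of the substrate that has reacted at the end, teal
- part of the substrate that has reacted at the end, violet
- what raising the concentration of coupling partner from its lowest to its highest value here does to the part of the substrate that has reacted (changes below 5 percentage points count as none) (it rises / it falls / no change)

- what was read earlier has a scatter of 1 percentage point, one standard deviation

The first speaker reported that substrate falls roughly exponentially in both runs. She therefore took an apparent rate constant k, pseudo-first-order in substrate: the logarithm of charged over remaining substrate, divided by the time. Maple gave 0.171 h⁻¹ and elm gave 0.238 h⁻¹.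

The second speaker pointed out that the charge of coupling partner rose by a factor of 3.64, while k rose by less, a factor of 1.39. She reduced this to one number, n = 0.254. This is the partner order: the logarithm of the rise in k over the logarithm of the rise in charge.

The chair ruled that each new flask takes maple's k times its charge ratio to maple, raised to n. The part reacted is then one minus the exponential of minus k times the time. That reckoning gave 37.8% for green, 43.2% for teal and 49.0% for violet. The rise of 11 percentage points is larger than the margin, so the meeting expected a rise. The second speaker warned that green's charge is lower than maple's, so green is an extrapolation.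

The forecast, with “A shallow power law” among its grounds, gives 35%, 43% and 49% for green, teal and violet and says it rises, and it stands lower than this reckoning at green.

The flasks gave 36.1% for green, 44.9% for teal and 50.1% for violet, so it rises, by 14 points.

    coupling partner + free catalyst ⇌ catalyst intermediate A (K = 2100 M⁻¹, k = 8410 M⁻¹ h⁻¹)
    catalyst intermediate A ⇌ released group + catalyst intermediate B (K = 0.0882 M, k = 255 h⁻¹)
    substrate + catalyst intermediate B → catalyst intermediate C (k = 12200 M⁻¹ h⁻¹)
    catalyst intermediate C → free catalyst + product (k = 1140 h⁻¹)
    coupling partner + released group ⇌ idle adduct, settled at all times (K = 46.4 M⁻¹)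

In teal, coupling partner kept reacting with free catalyst, with 54% of that step's turnover up to 3.00 h done by 1.50 h, while released group reached 3.52 mM and idle adduct 5.47 mM at 3.00 h. Substrate meanwhile met catalyst intermediate B, which held 46.1% of the catalyst at 3.00 h, more than any other form. For a further flask like teal but charged with 19 mM of coupling partner, n of 0.254 reckons 36.0%. That flask gave 32.5%.

(The runs come from a simulation with made-up constants, and the scatter is random.)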